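**Strategy.** Both halves of the target are (−)-epicatechin 3-O-gallate, so one protected monomer serves twice, and everything rests on building its pyran ring C by a [3+3] union. In ring C the benzylic carbon C4 and the aryl carbon C8a sit 1,3 to each other on ring A, facing C3 and O1, which flank C2. The key step therefore joins an ortho-bromobenzyl bromide (ring A, twofold electrophile) to the enolate of an α-silyloxy aryl ketone (O1–C2=C3, twofold nucleophile): C-benzylation makes C3–C4, CuI-catalysed enolate O-arylation makes O1–C8a. Both stereocentres follow by hydrogenation under dynamic kinetic resolution; C8 bromine then steers the 4β→6 coupling.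

Key step: step 5

Assumption: in step 7 the sense of induction of RuCl2[(S)-binap][(R,R)-dpen] is taken by analogy with racemic 2-substituted cyclohexanones, which maps onto (2R,3R) here; should the analogy not hold, the mirror-image catalyst is the one meant.

Step 1
Reactants: 1 1,3-bis(benzyloxy)-5-bromobenzene
Product: 2 2-bromo-4,6-bis(benzyloxy)benzaldehyde
Conditions: POCl3, DMF, 0 to 70 °C; then H2O, 0 °C
Reagents that add atoms: N,N-dimethylformamide CN(C)C=O; water O
Why: Vilsmeier–Haack formylation; the chloroiminium electrophile should enter ortho to bromine and para to a benzyloxy group, the position between the two ethers being the more hindered one.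

Step 2
Reactants: 2 2-bromo-4,6-bis(benzyloxy)benzaldehyde
Product: 3 [2-bromo-4,6-bis(benzyloxy)phenyl]methanol
Conditions: NaBH4, THF/MeOH, 0 °C
Reagents that add atoms: none
Why: Hydride reduction of the aryl aldehyde by NaBH4 leaves the aryl bromide and the benzyl ethers untouched.

Step 3
Reactants: 3 [2-bromo-4,6-bis(benzyloxy)phenyl]methanol
Product: 4 1,5-bis(benzyloxy)-3-bromo-2-(bromomethyl)benzene
Conditions: PBr3, Et2O, 0 °C; used at once
Reagents that add atoms: phosphorus tribromide BrP(Br)Br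
Why: Bromination of the benzylic alcohol with PBr3 (SN2 on the phosphite ester); the electron-rich bromide is taken on without storage.

Step 4
Reactants: 5 1-[3,4-bis(benzyloxy)phenyl]ethanone
Product: 8 1-[3,4-bis(benzyloxy)phenyl]-2-[(triisopropylsilyl)oxy]ethanone, via triisopropylsilyl enol ether 6 (not isolated), via silyloxy epoxide 7 (not isolated)
Conditions: i-Pr3SiOTf, Et3N, CH2Cl2, 0 °C to rt; aqueous wash; then mCPBA, CH2Cl2, 0 °C
Reagents that add atoms: triisopropylsilyl trifluoromethanesulfonate CC(C)[Si](C(C)C)(C(C)C)OS(=O)(=O)C(F)(F)F; 3-chloroperbenzoic acid O=C(OO)c1cccc(Cl)c1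
Why: Rubottom oxidation: soft enolisation gives the silyl enol ether, mCPBA epoxidises it, and acid-promoted opening of the epoxide with a 1,4 silyl shift should deliver the α-silyloxy ketone; no stereocentre remains.

Step 5
Reactants: 8 1-[3,4-bis(benzyloxy)phenyl]-2-[(triisopropylsilyl)oxy]ethanone; 4 1,5-bis(benzyloxy)-3-bromo-2-(bromomethyl)benzene
Product: 10 5,7-bis(benzyloxy)-2-[3,4-bis(benzyloxy)phenyl]-3-[(triisopropylsilyl)oxy]-4H-chromene, via C-benzylated ketone 9 (not isolated)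
Conditions: LiN(SiMe3)2, THF, −78 °C; 4, −78 to 0 °C; then, in the same flask, CuI (10 mol %), 1,10-phenanthroline (20 mol %), Cs2CO3, DMF, 90 °C
Reagents that add atoms: none
Why: The lithium enolate of 8 is benzylated on carbon by the activated bromide 4 (SN2 enolate alkylation, bond C3–C4) to give ketone 9; Cs2CO3 then re-forms the enolate, whose oxygen O1 displaces the ortho bromide at C8a under CuI/1,10-phenanthroline catalysis (Ullmann-type enolate O-arylation at monovalent copper, bond O1–C8a). The closest known reaction types are the CuI-catalysed domino C-benzylation/O-arylation of 1,3-dicarbonyl compounds with 2-bromobenzyl bromides to 4H-chromenes and the CuI-mediated cyclisation of ketone enolates onto ortho-bromoarenes. Ring C closes in a 6-exo mode by attack of the enolate oxygen on the aryl carbon; closure through carbon would need a four-membered ring and is excluded. No stereocentre is set here: the racemic C3 centre of 9 is erased on enolisation, and C2 and C3 are both set in step 7. The step needs C- over O-benzylation, which the lithium enolate in THF should secure, and O1- over O3-arylation, which the bulky triisopropylsilyl group should secure by resisting the 1,4 O-to-O shift that would free O3.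

Step 6
Reactants: 10 5,7-bis(benzyloxy)-2-[3,4-bis(benzyloxy)phenyl]-3-[(triisopropylsilyl)oxy]-4H-chromene
Product: 11 racemic 5,7-bis(benzyloxy)-2-[3,4-bis(benzyloxy)phenyl]chroman-3-one
Conditions: Bu4NF, AcOH, THF, 0 °C, argon; crude ketone used directly
Reagents that add atoms: none
Why: Fluoride cleaves the silyl enol ether at silicon to the C3 enolate, which acetic acid protonates at C2, so the ketone should form regiospecifically at C3 (desilylation of a silyl enol ether); C2 is racemic.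

Step 7
Reactants: 11 racemic 5,7-bis(benzyloxy)-2-[3,4-bis(benzyloxy)phenyl]chroman-3-one
Product: 12 (2R,3R)-5,7-bis(benzyloxy)-2-[3,4-bis(benzyloxy)phenyl]chroman-3-ol (5,7,3′,4′-tetra-O-benzyl-(−)-epicatechin)
Conditions: RuCl2[(S)-binap][(R,R)-dpen] (1 mol %), KOt-Bu (10 mol %), H2 (10 atm), i-PrOH/toluene, 25 °C
Reagents that add atoms: none
Why: Noyori-type asymmetric ketone hydrogenation under dynamic kinetic resolution: KOt-Bu racemises the doubly activated C2 through the enolate, the catalyst should reduce the (2R)-ketone faster and deliver hydride to C3 trans to the equatorial aryl group, giving the 2,3-cis alcohol with both stereocentres set at once.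

Step 8
Reactants: 12 (2R,3R)-5,7-bis(benzyloxy)-2-[3,4-bis(benzyloxy)phenyl]chroman-3-ol
Product: 13 (2R,3R)-8-bromo-5,7-bis(benzyloxy)-2-[3,4-bis(benzyloxy)phenyl]chroman-3-ol
Conditions: NBS, CH2Cl2, −40 °C to rt
Reagents that add atoms: N-bromosuccinimide O=C1CCC(=O)N1Br
Why: Electrophilic aromatic bromination of the phloroglucinol-type ring A; C8 should react in preference to C6, which is flanked by two benzyloxy groups, and the bromine blocks C8 for the later coupling.

Step 9
Reactants: 13 (2R,3R)-8-bromo-5,7-bis(benzyloxy)-2-[3,4-bis(benzyloxy)phenyl]chroman-3-ol; 14 3,4,5-tris(benzyloxy)benzoic acid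
Product: 15 (2R,3R)-8-bromo-5,7-bis(benzyloxy)-2-[3,4-bis(benzyloxy)phenyl]chroman-3-yl 3,4,5-tris(benzyloxy)benzoate (nucleophilic lower unit)
Conditions: DCC, DMAP, CH2Cl2, rt
Reagents that add atoms: none
Why: Steglich esterification of the axial C3 hydroxyl; no stereocentre is touched.

Step 10
Reactants: 13 (2R,3R)-8-bromo-5,7-bis(benzyloxy)-2-[3,4-bis(benzyloxy)phenyl]chroman-3-ol
Product: 16 (2R,3R,4S)-8-bromo-5,7-bis(benzyloxy)-2-[3,4-bis(benzyloxy)phenyl]-4-(2-ethoxyethoxy)chroman-3-ol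
Conditions: DDQ, 2-ethoxyethanol, CH2Cl2, rt
Reagents that add atoms: 2-ethoxyethanol CCOCCO
Why: DDQ abstracts hydride from the benzylic C4 position activated by ring A (benzylic oxidation) and the alcohol should trap the cation trans to the C3 hydroxyl, giving the 4β ether; plain benzyl ethers are inert to DDQ.

Step 11
Reactants: 16 (2R,3R,4S)-8-bromo-5,7-bis(benzyloxy)-2-[3,4-bis(benzyloxy)phenyl]-4-(2-ethoxyethoxy)chroman-3-ol; 14 3,4,5-tris(benzyloxy)benzoic acid
Product: 17 (2R,3R,4S)-8-bromo-5,7-bis(benzyloxy)-2-[3,4-bis(benzyloxy)phenyl]-4-(2-ethoxyethoxy)chroman-3-yl 3,4,5-tris(benzyloxy)benzoate (electrophilic upper unit)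
Conditions: DCC, DMAP, CH2Cl2, rt
Reagents that add atoms: none
Why: Steglich esterification; the C4 acetal-type ether is stable to these neutral conditions.

Step 12
Reactants: 17 electrophilic upper unit; 15 nucleophilic lower unit (3 equiv, excess recovered)
Product: 18 tetradeca-O-benzyl-8,8′-dibromo-procyanidin B-5 3,3′-di-O-gallate (upper C4β bonded to lower C6)
Conditions: TMSOTf (0.3 equiv), CH2Cl2, −78 to −30 °C
Reagents that add atoms: none
Why: Lewis-acid ionisation of the C4 ether gives a cation stabilised by ring A, the 3-O-acyl group shields the α face (neighbouring-group participation), and C6 of 15, the only free position on its ring A, should attack from the β face, trans to the ester (Friedel–Crafts-type interflavan coupling); bromine on C8 of 17 stops self-condensation there.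

Step 13
Reactants: 18 tetradeca-O-benzyl-8,8′-dibromo-procyanidin B-5 3,3′-di-O-gallate
Product: 19 procyanidin B-5 3,3′-di-O-gallate
Conditions: H2 (1 atm), Pd(OH)2/C, Et3N (2.2 equiv), THF/MeOH/H2O, rt
Reagents that add atoms: none
Why: Hydrogenolysis over Pd(OH)2/C should remove all fourteen benzyl ethers and, with Et3N as HBr scavenger, both aryl bromides; the esters, the interflavan bond and all five stereocentres are untouched.

**Compound list**

1 | 1,3-bis(benzyloxy)-5-bromobenzene | Brc1cc(OCc2ccccc2)cc(OCc2ccccc2)c1 | starting material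
2 | 2-bromo-4,6-bis(benzyloxy)benzaldehyde | O=Cc1c(Br)cc(OCc2ccccc2)cc1OCc1ccccc1 | intermediate
3 | [2-bromo-4,6-bis(benzyloxy)phenyl]methanol | OCc1c(Br)cc(OCc2ccccc2)cc1OCc1ccccc1 | intermediate
4 | 1,5-bis(benzyloxy)-3-bromo-2-(bromomethyl)benzene | BrCc1c(Br)cc(OCc2ccccc2)cc1OCc1ccccc1 | intermediate
5 | 1-[3,4-bis(benzyloxy)phenyl]ethanone | CC(=O)c1ccc(OCc2ccccc2)c(OCc2ccccc2)c1 | starting material
6 | {1-[3,4-bis(benzyloxy)phenyl]ethenyloxy}triisopropylsilane | C=C(O[Si](C(C)C)(C(C)C)C(C)C)c1ccc(OCc2ccccc2)c(OCc2ccccc2)c1 | intermediate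
7 | racemic 2-[3,4-bis(benzyloxy)phenyl]-2-[(triisopropylsilyl)oxy]oxirane | CC(C)[Si](OC1(CO1)c1ccc(OCc2ccccc2)c(OCc2ccccc2)c1)(C(C)C)C(C)C | intermediate
8 | 1-[3,4-bis(benzyloxy)phenyl]-2-[(triisopropylsilyl)oxy]ethanone | O=C(CO[Si](C(C)C)(C(C)C)C(C)C)c1ccc(OCc2ccccc2)c(OCc2ccccc2)c1 | intermediate
9 | racemic 1-[3,4-bis(benzyloxy)phenyl]-3-[2-bromo-4,6-bis(benzyloxy)phenyl]-2-[(triisopropylsilyl)oxy]propan-1-one | O=C(C(Cc1c(Br)cc(OCc2ccccc2)cc1OCc1ccccc1)O[Si](C(C)C)(C(C)C)C(C)C)c1ccc(OCc2ccccc2)c(OCc2ccccc2)c1 | intermediate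
10 | 5,7-bis(benzyloxy)-2-[3,4-bis(benzyloxy)phenyl]-3-[(triisopropylsilyl)oxy]-4H-chromene | CC(C)[Si](OC1=C(c2ccc(OCc3ccccc3)c(OCc3ccccc3)c2)Oc2cc(OCc3ccccc3)cc(OCc3ccccc3)c2C1)(C(C)C)C(C)C | intermediate
11 | racemic 5,7-bis(benzyloxy)-2-[3,4-bis(benzyloxy)phenyl]chroman-3-one | O=C1Cc2c(OCc3ccccc3)cc(OCc3ccccc3)cc2OC1c1ccc(OCc2ccccc2)c(OCc2ccccc2)c1 | intermediate
12 | (2R,3R)-5,7-bis(benzyloxy)-2-[3,4-bis(benzyloxy)phenyl]chroman-3-ol | O[C@@H]1Cc2c(OCc3ccccc3)cc(OCc3ccccc3)cc2O[C@@H]1c1ccc(OCc2ccccc2)c(OCc2ccccc2)c1 | intermediate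
13 | (2R,3R)-8-bromo-5,7-bis(benzyloxy)-2-[3,4-bis(benzyloxy)phenyl]chroman-3-ol | O[C@@H]1Cc2c(OCc3ccccc3)cc(OCc3ccccc3)c(Br)c2O[C@@H]1c1ccc(OCc2ccccc2)c(OCc2ccccc2)c1 | intermediate
14 | 3,4,5-tris(benzyloxy)benzoic acid | OC(=O)c1cc(OCc2ccccc2)c(OCc2ccccc2)c(OCc2ccccc2)c1 | starting material
15 | (2R,3R)-8-bromo-5,7-bis(benzyloxy)-2-[3,4-bis(benzyloxy)phenyl]chroman-3-yl 3,4,5-tris(benzyloxy)benzoate | O=C(O[C@@H]1Cc2c(OCc3ccccc3)cc(OCc3ccccc3)c(Br)c2O[C@@H]1c1ccc(OCc2ccccc2)c(OCc2ccccc2)c1)c1cc(OCc2ccccc2)c(OCc2ccccc2)c(OCc2ccccc2)c1 | intermediate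
16 | (2R,3R,4S)-8-bromo-5,7-bis(benzyloxy)-2-[3,4-bis(benzyloxy)phenyl]-4-(2-ethoxyethoxy)chroman-3-ol | O[C@@H]1[C@@H](OCCOCC)c2c(OCc3ccccc3)cc(OCc3ccccc3)c(Br)c2O[C@@H]1c1ccc(OCc2ccccc2)c(OCc2ccccc2)c1 | intermediate
17 | (2R,3R,4S)-8-bromo-5,7-bis(benzyloxy)-2-[3,4-bis(benzyloxy)phenyl]-4-(2-ethoxyethoxy)chroman-3-yl 3,4,5-tris(benzyloxy)benzoate | O=C(O[C@@H]1[C@@H](OCCOCC)c2c(OCc3ccccc3)cc(OCc3ccccc3)c(Br)c2O[C@@H]1c1ccc(OCc2ccccc2)c(OCc2ccccc2)c1)c1cc(OCc2ccccc2)c(OCc2ccccc2)c(OCc2ccccc2)c1 | intermediate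
18 | tetradeca-O-benzyl-8,8′-dibromo-procyanidin B-5 3,3′-di-O-gallate (two units of 15-type, upper C4β to lower C6) | O=C(O[C@@H]1[C@@H](c2c(OCc3ccccc3)c(Br)c3c(c2OCc2ccccc2)C[C@@H](OC(=O)c2cc(OCc4ccccc4)c(OCc4ccccc4)c(OCc4ccccc4)c2)[C@@H](c2ccc(OCc4ccccc4)c(OCc4ccccc4)c2)O3)c2c(OCc3ccccc3)cc(OCc3ccccc3)c(Br)c2O[C@@H]1c1ccc(OCc2ccccc2)c(OCc2ccccc2)c1)c1cc(OCc2ccccc2)c(OCc2ccccc2)c(OCc2ccccc2)c1 | intermediate
19 | procyanidin B-5 3,3′-di-O-gallate | O=C(O[C@@H]1[C@@H](c2c(O)cc3c(c2O)C[C@@H](OC(=O)c2cc(O)c(O)c(O)c2)[C@@H](c2ccc(O)c(O)c2)O3)c2c(O)cc(O)cc2O[C@@H]1c1ccc(O)c(O)c1)c1cc(O)c(O)c(O)c1 | target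

**Totals.** Total step count: 13. Longest linear sequence: 11 steps (1, 2, 3, 5, 6, 7, 8, 10, 11, 12, 13); steps 4 and 9 are side branches.

**Steps most likely to fail**

Step 5. The silyl group may shift between O3 and O1 in the hot enolate, which would divert the O-arylation to a five-membered ring. Bromide 4 may also ionise and decompose before C-alkylation. The fallback sets out from aldehyde 2 and ketone 5 and makes the C3–C4 bond by condensation instead. Claisen–Schmidt condensation (KOH, EtOH/THF) should give the chalcone F1. Conjugate reduction with [CuH(PPh3)]6 and a silane should give the dihydrochalcone F2. CuI-catalysed intramolecular enolate O-arylation (CuI, K3PO4, DMF, 105 °C) should give the flav-2-ene F3. Hydroboration–oxidation (BH3·THF; then NaOH, H2O2) should give the racemic trans-flavan-3-ol F4. Dess–Martin oxidation then comes back to the route at ketone 11.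

Step 7. The catalyst may discriminate poorly between the two interconverting ketone enantiomers, or reduction may outpace racemisation at C2. The fallback sets out from ketone 11 and separates substrate-controlled reduction from resolution. LiBH(s-Bu)3 (THF, −78 °C) should add hydride trans to the aryl group and give the racemic cis alcohol F5. Esterification with (R)-2-methoxy-2-phenylacetic acid (DCC, DMAP) gives two diastereomeric esters, from which the (2R,3R) ester F6 is separated by chromatography. Methanolysis (K2CO3, MeOH/THF) comes back to the route at 12.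

Step 12. The hindered, bromine-deactivated C6 of 15 may attack so slowly that the cation from 17 is lost to self-condensation at its own C6 or to elimination. The fallback sets out from 16 and 13 and changes the order of events. The two free alcohols are coupled first (TMSOTf, CH2Cl2, −78 °C), where both partners are less hindered, to give the dimeric diol F7. Twofold Steglich esterification with acid 14 (DCC, DMAP) then comes back to the route at 18.

**Further compounds**

F1 | step 5 | (E)-1-[3,4-bis(benzyloxy)phenyl]-3-[2-bromo-4,6-bis(benzyloxy)phenyl]prop-2-en-1-one | O=C(/C=C/c1c(Br)cc(OCc2ccccc2)cc1OCc1ccccc1)c1ccc(OCc2ccccc2)c(OCc2ccccc2)c1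
F2 | step 5 | 1-[3,4-bis(benzyloxy)phenyl]-3-[2-bromo-4,6-bis(benzyloxy)phenyl]propan-1-one | O=C(CCc1c(Br)cc(OCc2ccccc2)cc1OCc1ccccc1)c1ccc(OCc2ccccc2)c(OCc2ccccc2)c1
F3 | step 5 | 5,7-bis(benzyloxy)-2-[3,4-bis(benzyloxy)phenyl]-4H-chromene | C1(c2ccc(OCc3ccccc3)c(OCc3ccccc3)c2)=CCc2c(OCc3ccccc3)cc(OCc3ccccc3)cc2O1
F4 | step 5 | racemic trans-5,7-bis(benzyloxy)-2-[3,4-bis(benzyloxy)phenyl]chroman-3-ol (both enantiomers) | O[C@H]1Cc2c(OCc3ccccc3)cc(OCc3ccccc3)cc2O[C@@H]1c1ccc(OCc2ccccc2)c(OCc2ccccc2)c1.O[C@@H]1Cc2c(OCc3ccccc3)cc(OCc3ccccc3)cc2O[C@H]1c1ccc(OCc2ccccc2)c(OCc2ccccc2)c1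
F5 | step 7 | racemic cis-5,7-bis(benzyloxy)-2-[3,4-bis(benzyloxy)phenyl]chroman-3-ol (12 and its enantiomer) | O[C@@H]1Cc2c(OCc3ccccc3)cc(OCc3ccccc3)cc2O[C@@H]1c1ccc(OCc2ccccc2)c(OCc2ccccc2)c1.O[C@H]1Cc2c(OCc3ccccc3)cc(OCc3ccccc3)cc2O[C@H]1c1ccc(OCc2ccccc2)c(OCc2ccccc2)c1
F6 | step 7 | (2R,3R)-5,7-bis(benzyloxy)-2-[3,4-bis(benzyloxy)phenyl]chroman-3-yl (R)-2-methoxy-2-phenylacetate | CO[C@@H](C(=O)O[C@@H]1Cc2c(OCc3ccccc3)cc(OCc3ccccc3)cc2O[C@@H]1c1ccc(OCc2ccccc2)c(OCc2ccccc2)c1)c1ccccc1
F7 | step 12 | octa-O-benzyl-8,8′-dibromo-procyanidin B-5 (3,3′-diol, upper C4β to lower C6) | O[C@@H]1[C@@H](c2c(OCc3ccccc3)c(Br)c3c(c2OCc2ccccc2)C[C@@H](O)[C@@H](c2ccc(OCc4ccccc4)c(OCc4ccccc4)c2)O3)c2c(OCc3ccccc3)cc(OCc3ccccc3)c(Br)c2O[C@@H]1c1ccc(OCc2ccccc2)c(OCc2ccccc2)c1
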